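**Plan**

1. Ring numbering used below: C1 (CH–OAc), C2 (CH2), C3 (CH–CH3), C4/C5 (cyclopropane CH's), C6 and C7 (α- and β-carbon of the butenolide), C8 (CH carrying the side chain).
2. Retrosynthetic cuts, in order: the C–OOH bond (singlet-oxygen ene reaction), the prenyl terminus (B-alkyl Suzuki coupling), C1–O (ketone reduction, acetylation), then C1–C2 and C7–C8 together. The last cut removes C1–C8 as a ketene equivalent and leaves a cyclopropa-fused cyclohexene lactone with a C2=C7 double bond.
3. Enabling feature: the two-carbon unit C1–C8 lies between C2 and the butenolide β-carbon C7, and the neighbour C6 is α to the lactone carbonyl. A cyclobutane built across C2=C7 can therefore be cut along the old C2–C7 bond by a C6 enolate, which turns the six- plus four-membered rings into the cyclooctene and creates the butenolide in the same event.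
4. Forward order: dihydrofuran and cyclohexa-1,4-diene together (rhodium [4+2] of sorbaldehyde dipropargyl acetal), lactone, cyclopropane, cyclobutanone (keteniminium [2+2] with an (S)-3-methylpent-4-enamide), ring expansion, side-chain completion.
5. Stereochemistry: C3 from the chiral rhodium catalyst; cyclopropane anti to the C3 methyl; side-chain methyl from an Evans auxiliary; C8 by equilibration; C1 by CBS reduction; E-alkene from the ene reaction.

Key step: step 9

Remark (assumption): the sense of induction of the chiral rhodium catalyst in step 2 cannot be predicted safely; the ligand antipode that gives the (5S,7aR) series is the one intended.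

**Route**

Step 1
Reactants: 1 (2E,4E)-hexa-2,4-dienal (sorbaldehyde); 2 prop-2-yn-1-ol
Product: 3 (2E,4E)-1,1-bis(prop-2-yn-1-yloxy)hexa-2,4-diene
Conditions: 2 (3 equiv), p-TsOH (cat.), cyclohexane, Dean–Stark, reflux
Reagents that add atoms: none
Why: Acid-catalysed acetalisation of an enal with an unhindered primary alcohol under removal of water; no stereocenter is formed.

Step 2
Reactants: 3
Product: 4 (5S,7aR)-5-methyl-1-(prop-2-yn-1-yloxy)-1,3,5,7a-tetrahydroisobenzofuran (both C-1 epimers)
Conditions: [RhCl(C7H8)]2 (2.5 mol %), (R,R)-Me-DuPhos (6 mol %), AgSbF6 (10 mol %), CH2Cl2, rt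
Reagents that add atoms: none
Why: Intramolecular [4+2] cycloaddition of an oxygen-tethered 1,3-dien-8-yne under cationic monovalent rhodium catalysis (rhodacycle formation, reductive elimination); the (E,E)-diene places the methyl and the acetal carbon cis on the new cyclohexa-1,4-diene and the chiral diphosphine selects the diene face, which fixes C-5 and C-7a.

Step 3
Reactants: 4
Product: 5 (5S,7aR)-5-methyl-1,3,5,7a-tetrahydroisobenzofuran-1-ol (lactol; anomers)
Conditions: PPTS (cat.), acetone–H2O, rt
Reagents that add atoms: water, O
Why: Mild hydrolysis of a 2-alkoxy-tetrahydrofuran-type acetal, which should leave the skipped diene and both stereocenters untouched.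

Step 4
Reactants: 5
Product: 6 (5S,7aR)-5-methyl-5,7a-dihydroisobenzofuran-1(3H)-one
Conditions: Dess–Martin periodinane, CH2Cl2, 0 °C to rt
Reagents that add atoms: none
Why: Lactol-to-lactone oxidation under non-basic conditions, chosen so that the doubly allylic C-7a–H is neither removed nor the ring aromatised.

Step 5
Reactants: 6
Product: 7 (5S,6S,7S,7aR)-5-methyl-6,7-methano-5,6,7,7a-tetrahydroisobenzofuran-1(3H)-one (cyclopropane trans to the methyl; C3a=C4 double bond)
Conditions: Et2Zn, CH2I2, CH2Cl2, –10 °C to rt
Reagents that add atoms: diiodomethane, ICI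
Why: Simmons–Smith (Furukawa) cyclopropanation; the zinc carbenoid should prefer the cis-disubstituted C6=C7 alkene over the C3a=C4 alkene (deactivated by the allylic acyloxy group and hindered at the ring fusion) and should attack the face opposite to the C-5 methyl and the C-7a–C-1 bond, which sets the cyclopropane trans to the methyl.

Step 6
Reactants: 8 (R)-4-benzyloxazolidin-2-one; 9 (E)-but-2-enoyl chloride
Product: 10 (R)-4-benzyl-3-[(E)-but-2-enoyl]oxazolidin-2-one
Conditions: n-BuLi, THF, –78 °C; then 9, –78 to 0 °C
Reagents that add atoms: none
Why: N-acylation of the lithiated oxazolidinone (loading of the Evans auxiliary).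

Step 7
Reactants: 10
Product: 11 (R)-4-benzyl-3-[(S)-3-methylpent-4-enoyl]oxazolidin-2-one
Conditions: CH2=CHMgBr, CuBr·SMe2 (30 mol %), THF, –78 to –20 °C
Reagents that add atoms: vinylmagnesium bromide, C=C[Mg]Br
Why: Copper-mediated conjugate addition to the magnesium-chelated syn-s-cis N-enoyl oxazolidinone; the vinyl group adds to the β-carbon on the face opposite to the benzyl group, which should give the (S)-configured methyl-bearing center.

Step 8
Reactants: 11
Product: 12 (S)-N,N,3-trimethylpent-4-enamide
Conditions: Me2NH·HCl, AlMe3, CH2Cl2, 0 °C to rt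
Reagents that add atoms: dimethylamine hydrochloride, CNC.Cl
Why: Aluminium amide transamination at the exocyclic imide carbonyl (as in Weinreb amide formation from Evans imides); the β-stereocenter cannot epimerise and the auxiliary is recovered.

Step 9
Reactants: 12; 7
Product: 15 tetracyclic keto lactone (cyclobutanone fused across C-3a/C-4 of 7; C=O carbon on C-4; carbon bearing the but-3-en-2-yl group on C-3a; cyclobutane on the cyclopropane face; epimers at the side-chain-bearing carbon), via keteniminium triflate 13 (not isolated), via cyclobutaniminium triflate 14 (not isolated)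
Conditions: Tf2O, 2,4,6-collidine, ClCH2CH2Cl, –25 °C (slow addition of 12) then 70 °C; then H2O, reflux
Reagents that add atoms: water, O
Why: O-triflation of 12 and loss of TfOH give the keteniminium ion 13, whose electrophilic sp carbon (future C1) bonds to the less substituted alkene carbon C-4 of 7 (future C2) while positive charge builds at the fully substituted C-3a (future C7), onto which the enamine carbon (future C8) then collapses, so both ring bonds form in one asynchronous [2+2] event. The closest known reaction type is the Ghosez cycloaddition of aldo-keteniminium salts with trisubstituted cycloalkenes. The one ring closed is the cyclobutane, by an intermolecular two-bond [2+2] annulation across the ring alkene, the second bond arising by ion-pair collapse. Three stereocenters arise (C-4, C-3a and the side-chain-bearing carbon): the first two are set by approach on the face opposite to the C-5 methyl and the C-7a–C-1 bond, which is also the only face that keeps the lactone cis-fused, the third is not controlled, and none of them survives (C2 becomes CH2, C7 becomes sp2, C8 is set again in step 11). The step therefore needs only regio- and chemoselectivity: the preference for the tertiary cation fixes the orientation, the trisubstituted ring alkene should outrun the monosubstituted vinyl groups, and the vinyl group of 13 sits one carbon from the ketene carbon and so cannot cyclise onto it (a prenyl terminus would, which is why it is added only in step 14).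

Step 10
Reactants: 15
Product: 16 tert-butyldimethylsilyl enol ether of 15 (cyclobutene double bond between the silyloxy carbon and the side-chain-bearing carbon)
Conditions: TBSOTf, Et3N, CH2Cl2, –78 to 0 °C
Reagents that add atoms: tert-butyldimethylsilyl triflate, CC(C)(C)[Si](C)(C)OS(=O)(=O)C(F)(F)F
Why: Soft enolisation and O-silylation of the cyclobutanone (much more acidic than the lactone) toward the side-chain-bearing carbon, because the other enol ether would put an sp2 carbon at the ring fusion; both epimers of 15 converge.

Step 11
Reactants: 16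
Product: 18 ring-expanded keto butenolide (C1 ketone; C6=C7 butenolide; (3R,4S,5S,8S); (R)-but-3-en-2-yl at C8), via potassium trienolate 17 (not isolated)
Conditions: KN(SiMe3)2, THF, –78 to 0 °C; then AcOH, Bu4NF, THF, 0 °C to rt
Reagents that add atoms: none
Why: Proposed new method: KN(SiMe3)2 removes the only acidic proton left (C-7a–H, α to the lactone carbonyl, the ketone being masked), and the enolate, a strong π-donor on the sp3 carbon of the cyclobutene, pushes out the bond it shares with the six-membered ring (old C2–C7), because only that cleavage releases a stabilised carbanion (a 2-silyloxyallyl anion that is at once the γ-end of the new butenolide dienolate, whereas cleavage of the other ring bond would give a vinyl anion) and about 30 kcal/mol of cyclobutene strain is lost; the closest known reaction types are the oxy-anion-accelerated 4π-electrocyclic opening of 3-oxidocyclobutenes and the retro-aldol opening of [2+2] adducts (de Mayo); buffered fluoride then frees the C1 ketone, and C8–H (α to the ketone, γ to the butenolide) should equilibrate to the epimer in which methyl and side chain are both pseudo-equatorial (trans across the ring, as in the target), with the double bond resting in the butenolide.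

Step 12
Reactants: 18
Product: 19 (1R)-alcohol (OH cis to the side chain at C8)
Conditions: (S)-2-methyl-CBS-oxazaborolidine (0.5 equiv), catecholborane, toluene, –78 °C
Reagents that add atoms: none
Why: Corey–Bakshi–Shibata reduction; the catalyst should distinguish the α-branched C8 flank (large) from the C2 methylene flank (small) and deliver hydride to give the (R)-carbinol, while the non-basic conditions leave the acidic C8–H, the lactone and the vinyl group alone.

Step 13
Reactants: 19
Product: 20 (1R)-acetate with vinyl-terminated side chain
Conditions: Ac2O, pyridine, DMAP (cat.), CH2Cl2, 0 °C to rt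
Reagents that add atoms: acetic anhydride, CC(=O)OC(C)=O
Why: Standard acylation of a secondary alcohol; no stereocenter is touched.

Step 14
Reactants: 20
Product: 22 acetoxycrenulide (side chain (R)-6-methylhept-5-en-2-yl), via alkylborane 21 (not isolated)
Conditions: 9-BBN-H, THF, 0 °C to rt; then (CH3)2C=CHBr, PdCl2(dppf) (5 mol %), AsPh3, Cs2CO3, H2O, DMF, rt
Reagents that add atoms: 1-bromo-2-methylprop-1-ene, CC(C)=CBr
Why: Anti-Markovnikov hydroboration of the only unhindered alkene followed by B-alkyl Suzuki–Miyaura coupling with a vinyl bromide; esters and the tetrasubstituted butenolide alkene should be inert and no stereocenter is involved.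

Step 15
Reactants: 22
Product: 23 target hydroperoxide CNP0205234.1
Conditions: O2, visible light, 5,10,15,20-tetraphenylporphyrin (cat.), CH2Cl2, 0 °C
Reagents that add atoms: dioxygen, O=O
Why: Schenck ene reaction of singlet oxygen with the trisubstituted side-chain alkene; hydrogen abstraction from the allylic CH2 gives the tertiary hydroperoxide with an E double bond, and the regioisomeric secondary hydroperoxide is the expected co-product to be separated; the electron-poor butenolide alkene should not react.

**Compound list**

1 | (2E,4E)-hexa-2,4-dienal | C/C=C/C=C/C=O | starting material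
2 | prop-2-yn-1-ol | C#CCO | starting material
3 | (2E,4E)-1,1-bis(prop-2-yn-1-yloxy)hexa-2,4-diene | C#CCOC(OCC#C)/C=C/C=C/C | intermediate
4 | (5S,7aR)-5-methyl-1-(prop-2-yn-1-yloxy)-1,3,5,7a-tetrahydroisobenzofuran, C-1 epimers | C#CCOC1OCC2=C[C@@H](C)C=C[C@@H]12 | intermediate
5 | (5S,7aR)-5-methyl-1,3,5,7a-tetrahydroisobenzofuran-1-ol | OC1OCC2=C[C@@H](C)C=C[C@@H]12 | intermediate
6 | (5S,7aR)-5-methyl-5,7a-dihydroisobenzofuran-1(3H)-one | O=C1OCC2=C[C@@H](C)C=C[C@@H]12 | intermediate
7 | (5S,6S,7S,7aR)-5-methyl-6,7-methano-5,6,7,7a-tetrahydroisobenzofuran-1(3H)-one | O=C1OCC2=C[C@@H](C)[C@@H]3C[C@@H]3[C@@H]12 | intermediate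
8 | (R)-4-benzyloxazolidin-2-one | O=C1OC[C@@H](Cc2ccccc2)N1 | starting material
9 | (E)-but-2-enoyl chloride | C/C=C/C(Cl)=O | starting material
10 | (R)-4-benzyl-3-[(E)-but-2-enoyl]oxazolidin-2-one | O=C1OC[C@@H](Cc2ccccc2)N1C(=O)/C=C/C | intermediate
11 | (R)-4-benzyl-3-[(S)-3-methylpent-4-enoyl]oxazolidin-2-one | O=C1OC[C@@H](Cc2ccccc2)N1C(=O)C[C@H](C)C=C | intermediate
12 | (S)-N,N,3-trimethylpent-4-enamide | CN(C)C(=O)C[C@H](C)C=C | intermediate
13 | keteniminium triflate from 12 | C=C[C@@H](C)C=C=[N+](C)C.[O-]S(=O)(=O)C(F)(F)F | intermediate (not isolated)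
14 | cyclobutaniminium triflate ([2+2] adduct of 13 and 7) | C=C[C@@H](C)C1C(=[N+](C)C)[C@@H]2[C@@H](C)[C@@H]3C[C@@H]3[C@H]3C(=O)OC[C@@]123.[O-]S(=O)(=O)C(F)(F)F | intermediate (not isolated)
15 | tetracyclic keto lactone (cyclobutanone; epimers at the side-chain-bearing carbon) | C=C[C@@H](C)C1C(=O)[C@@H]2[C@@H](C)[C@@H]3C[C@@H]3[C@H]3C(=O)OC[C@@]123 | intermediate
16 | tert-butyldimethylsilyl enol ether of 15 (silyloxycyclobutene) | C=C[C@@H](C)C1=C(O[Si](C)(C)C(C)(C)C)[C@@H]2[C@@H](C)[C@@H]3C[C@@H]3[C@H]3C(=O)OC[C@@]123 | intermediate
17 | potassium trienolate of the ring-expanded silyl enol ether | C=C[C@@H](C)C1=C2COC([O-])=C2[C@H]2C[C@H]2[C@H](C)C=C1O[Si](C)(C)C(C)(C)C.[K+] | intermediate (not isolated)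
18 | ring-expanded keto butenolide (C1 ketone, vinyl-terminated side chain) | C=C[C@@H](C)[C@@H]1C(=O)C[C@@H](C)[C@@H]2C[C@@H]2C2=C1COC2=O | intermediate
19 | (1R)-alcohol | C=C[C@@H](C)[C@@H]1[C@H](O)C[C@@H](C)[C@@H]2C[C@@H]2C2=C1COC2=O | intermediate
20 | (1R)-acetate, vinyl-terminated side chain | C=C[C@@H](C)[C@@H]1[C@H](OC(C)=O)C[C@@H](C)[C@@H]2C[C@@H]2C2=C1COC2=O | intermediate
21 | B-alkyl-9-borabicyclo[3.3.1]nonane from 20 | C1CC2CCCC(C1)B2CC[C@@H](C)[C@@H]1[C@H](OC(C)=O)C[C@@H](C)[C@@H]2C[C@@H]2C2=C1COC2=O | intermediate (not isolated)
22 | acetoxycrenulide | CC(C)=CCC[C@@H](C)[C@@H]1[C@H](OC(C)=O)C[C@@H](C)[C@@H]2C[C@@H]2C2=C1COC2=O | intermediate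
23 | CNP0205234.1 (tertiary allylic hydroperoxide of acetoxycrenulide) | CC(=O)O[C@@H]1C[C@@H](C)[C@@H]2C[C@@H]2C2=C(COC2=O)[C@@H]1[C@H](C)C/C=C/C(C)(C)OO | target

**Count and risks**

Total step count: 15. Longest linear sequence: 12 steps (steps 1–5 and 9–15).

Steps most likely to fail:

1. Step 11 (Proposed new method). The lactone enolate may fail to open the cyclobutene because of poor overlap with the ring bond, the trienolate may decompose, or C8 may settle as an epimer mixture. Fallback with known chemistry, from 16 back to 18: thermal conrotatory 4π-electrocyclic ring opening of the silyloxycyclobutene (o-dichlorobenzene, 180 °C, base-washed sealed tube), the classical passage from bicyclo[4.2.0]oct-7-enes to cycloocta-1,3-dienes, should give the ring-expanded 2-silyloxy-1,3-diene F1. Bu4NF/AcOH would then give the conjugated enone isomer F2, and DBU in CH2Cl2 would move the double bond into the lactone and equilibrate C8 to reach 18.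

2. Step 9. The alkene of 7 is deactivated by the allylic acyloxy and acyl groups, so cycloaddition may be too slow against self-condensation of 13, or the cationic intermediate may lose the C-7a proton (ene-type acylation instead of ring closure). Fallback from 7 back to 15: LiAlH4 reduction to the diol F3 and silylation (TBSCl, imidazole) to the bis-silyl ether F4 remove the deactivating lactone. The same keteniminium cycloaddition with 12 would proceed through the iminium salt F5 and, after hydrolysis, give the cyclobutanone F6. HF·pyridine would free the keto diol F7, and TEMPO/PhI(OAc)2 should oxidise the less hindered CH2OH (on the CH carbon, not the neopentyl one) through the lactol to lactone 15.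

3. Step 5. Site selectivity between the two ring alkenes may be poor, or the carbenoid may attack the wrong face. Fallback from 4 back to 7: Pd(OAc)2-catalysed cyclopropanation with CH2N2 (Et2O, 0 °C), which is governed by sterics and leaves trisubstituted alkenes alone, applied to acetal 4 should give the cyclopropanated acetal F8. Hydrolysis (PPTS, aqueous acetone) would give the lactol F9, and Dess–Martin oxidation would give 7.

**Further compounds**

F1 | step 11 | ring-expanded 2-(tert-butyldimethylsilyloxy)-1,3-diene (C1=C2 and C7=C8; C6–H) | C=C[C@@H](C)C1=C2COC(=O)[C@@H]2[C@H]2C[C@H]2[C@H](C)C=C1O[Si](C)(C)C(C)(C)C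
F2 | step 11 | conjugated enone isomer of 18 (C7=C8 double bond; C6–H) | C=C[C@@H](C)C1=C2COC(=O)[C@@H]2[C@H]2C[C@H]2[C@H](C)CC1=O
F3 | step 9 | diol from reduction of 7 | OCC1=C[C@@H](C)[C@@H]2C[C@@H]2[C@H]1CO
F4 | step 9 | bis(tert-butyldimethylsilyl) ether of F3 | CC(C)(C)[Si](C)(C)OCC1=C[C@@H](C)[C@@H]2C[C@@H]2[C@H]1CO[Si](C)(C)C(C)(C)C
F5 | step 9 | cyclobutaniminium triflate from 13 and F4 | C=C[C@@H](C)C1C(=[N+](C)C)[C@@H]2[C@@H](C)[C@@H]3C[C@@H]3[C@@H](CO[Si](C)(C)C(C)(C)C)[C@]12CO[Si](C)(C)C(C)(C)C.[O-]S(=O)(=O)C(F)(F)F
F6 | step 9 | cyclobutanone bis-silyl ether | C=C[C@@H](C)C1C(=O)[C@@H]2[C@@H](C)[C@@H]3C[C@@H]3[C@@H](CO[Si](C)(C)C(C)(C)C)[C@]12CO[Si](C)(C)C(C)(C)C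
F7 | step 9 | keto diol | C=C[C@@H](C)C1C(=O)[C@@H]2[C@@H](C)[C@@H]3C[C@@H]3[C@@H](CO)[C@]12CO
F8 | step 5 | cyclopropanated acetal (6,7-methano derivative of 4) | C#CCOC1OCC2=C[C@@H](C)[C@@H]3C[C@@H]3[C@@H]12
F9 | step 5 | cyclopropanated lactol | OC1OCC2=C[C@@H](C)[C@@H]3C[C@@H]3[C@@H]12
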